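**Plan**

1. Locants used below: eight-membered ring C1 (CH carrying the side chain), C2=C3 (butenolide olefin; C2 bears C11H2–O, C3 bears C10=O), C4–C5–C6 (cyclopropane, C5 = CH2), C7 (CH–CH3), C8 (CH2), C9 (CH–OH); C1' is the side-chain CH.
2. Retrosynthesis: C7–H and C9–OH come from enone 29; the cyclooctenone is cut at C8–C9 and C6–C7 at once, which excises C7(CH3)–C8 as propyne and leaves aldehyde 27 carrying a 3-substituted cyclopropene. The butenolide is cut at C3–C10/O–C10 (CO) and at C2–C3, giving δ-lactone 14 and cyclopropenyl Weinreb amide 18.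
3. Forward: nitro-Michael addition, δ-lactone (a temporary ring that differentiates the three primary oxygens), C-acylation, enol triflate, carbonylative butenolide closure, then acetate, free cyclopropene and aldehyde. The rhodium-catalysed [6+2] annulation with propyne closes the eight-membered ring last, followed by two reductions.
4. Enabling feature: the cis-locked tetrasubstituted C2=C3 olefin holds the future C9 (as CHO) and the future C4–C5–C6 ring (as a cyclopropene with diastereotopic C5 and C6) six atoms apart on one side. The C–H bonds at C5 and C6 of the target are exactly those that a metal hydride addition to that strained olefin leaves.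
5. Stereochemistry: C1 and C1' from the catalyst-controlled Michael addition; C4 and C6 by desymmetrisation of the cyclopropene under control of C1 (allylic 1,3-strain); C9 by hydride addition anti to the side chain; C7 by hydroxyl-directed hydrogenation.

Key step: step 16

Remark: 20 is carried as its mixture of C2 epimers and enol form, since that centre becomes trigonal in step 10; 5 is racemic and loses its stereocentre in the same step.

**Route**

Step 1
Reactants: 1 pent-4-enal; 2 2-methylbut-2-ene
Product: 3 5-methylhex-4-enal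
Conditions: second-generation Grubbs catalyst (2 mol %), 2 (excess, co-solvent), CH2Cl2, 40 °C
Reagents that add atoms: none
Why: Olefin cross-metathesis exchanges the terminal methylene of 1 for the isopropylidene of 2, the trisubstituted product being inert to further metathesis and the aldehyde being tolerated.

Step 2
Reactants: 3 5-methylhex-4-enal; 4 nitromethane
Product: 6 (E)-6-methyl-1-nitrohepta-1,5-diene, via nitro alcohol 5 (not isolated)
Conditions: 4 (5 equiv), KOtBu (10 mol %), THF/t-BuOH, 0 °C; then (CF3CO)2O, Et3N, CH2Cl2, −10 °C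
Reagents that add atoms: none
Why: Henry (nitroaldol) addition followed by base-mediated elimination of the trifluoroacetate gives the conjugated nitroalkene as its thermodynamic (E) isomer.

Step 3
Reactants: 6 (E)-6-methyl-1-nitrohepta-1,5-diene; 7 methyl 4-oxobutanoate
Product: 8 methyl (3S,4S)-3-formyl-8-methyl-4-(nitromethyl)non-7-enoate
Conditions: (R)-2-[diphenyl(trimethylsilyloxy)methyl]pyrrolidine (10 mol %), PhCO2H (10 mol %), 7 (2 equiv), toluene, 0 °C
Reagents that add atoms: none
Why: Organocatalytic enamine Michael addition through the acyclic synclinal transition state gives the syn adduct, and the (R)-configured diarylprolinol silyl ether sets both C1 and C1' (as 3S,4S) under catalyst control.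

Step 4
Reactants: 8 methyl (3S,4S)-3-formyl-8-methyl-4-(nitromethyl)non-7-enoate
Product: 10 methyl (3S,4S)-3-[(tert-butyldimethylsilyloxy)methyl]-8-methyl-4-(nitromethyl)non-7-enoate, via hydroxy ester 9 (not isolated)
Conditions: NaBH4, MeOH, −40 °C, 15 min; aq. NH4Cl, extraction; then TBSCl, imidazole, CH2Cl2, 0 °C
Reagents that add atoms: tert-butyldimethylsilyl chloride, CC(C)(C)[Si](C)(C)Cl
Why: Chemoselective borohydride reduction of the epimerisable aldehyde (ester and nitro group untouched) and immediate silylation, which blocks closure of the 4-hydroxy ester to a five-membered lactone.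

Step 5
Reactants: 10 methyl (3S,4S)-3-[(tert-butyldimethylsilyloxy)methyl]-8-methyl-4-(nitromethyl)non-7-enoate
Product: 12 methyl (3S,4S)-3-[(tert-butyldimethylsilyloxy)methyl]-4-formyl-8-methylnon-7-enoate, via sodium nitronate 11 (not isolated)
Conditions: NaOMe, MeOH, 0 °C; then TiCl3 (aq., 4 equiv), NH4OAc buffer (pH 5–6), THF, 0 → 25 °C
Reagents that add atoms: water, O
Why: Nef reaction in its reductive form, in which TiCl3 reduces the nitronate to the imine and the buffered medium hydrolyses it to the aldehyde without cleaving the silyl ether or touching the olefin.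

Step 6
Reactants: 12 methyl (3S,4S)-3-[(tert-butyldimethylsilyloxy)methyl]-4-formyl-8-methylnon-7-enoate
Product: 14 (4S,5S)-4-[(tert-butyldimethylsilyloxy)methyl]-5-(4-methylpent-3-en-1-yl)oxan-2-one, via hydroxy ester 13 (not isolated)
Conditions: NaBH4, MeOH, 0 °C; then pyridinium p-toluenesulfonate (cat.), toluene, 60 °C
Reagents that add atoms: none
Why: Aldehyde reduction and acid-catalysed lactonisation of the 5-hydroxy ester give the six-membered lactone, a temporary ring that ties the C1' oxygen to C11 and leaves the C9 oxygen as the only silyl ether.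

Step 7
Reactants: 15 ethyl diazoacetate; 16 bis(trimethylsilyl)acetylene
Product: 17 ethyl 2,3-bis(trimethylsilyl)cycloprop-2-ene-1-carboxylate
Conditions: Rh2(OAc)4 (1 mol %), 16 (3 equiv), CH2Cl2, slow addition of 15, 40 °C
Reagents that add atoms: none
Why: Dirhodium-carbenoid cyclopropenation of the alkyne; the two silyl groups make the cyclopropene symmetric, hindered and storable.

Step 8
Reactants: 17 ethyl 2,3-bis(trimethylsilyl)cycloprop-2-ene-1-carboxylate
Product: 18 N-methoxy-N-methyl-2,3-bis(trimethylsilyl)cycloprop-2-ene-1-carboxamide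
Conditions: MeNH(OMe)·HCl (1.5 equiv), i-PrMgCl (3 equiv), THF, −20 → 0 °C
Reagents that add atoms: N,O-dimethylhydroxylamine hydrochloride, CNOC.Cl
Why: Aminolysis of the ester by the chloromagnesium amide (Weinreb amide formation), tolerated because the silyl-capped cyclopropene has no acidic vinylic hydrogen.

Step 9
Reactants: 14 (4S,5S)-4-[(tert-butyldimethylsilyloxy)methyl]-5-(4-methylpent-3-en-1-yl)oxan-2-one; 18 N-methoxy-N-methyl-2,3-bis(trimethylsilyl)cycloprop-2-ene-1-carboxamide
Product: 20 (4R,5S)-3-[2,3-bis(trimethylsilyl)cycloprop-2-ene-1-carbonyl]-4-[(tert-butyldimethylsilyloxy)methyl]-5-(4-methylpent-3-en-1-yl)oxan-2-one, via lithium enolate 19 (not isolated)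
Conditions: LiN(SiMe3)2 (2.1 equiv), THF, −78 °C; then 18 (1.2 equiv), −78 → −20 °C; aq. NH4Cl
Reagents that add atoms: none
Why: Claisen-type C-acylation of the lactone enolate by the Weinreb amide, whose chelated tetrahedral adduct prevents double addition; C4–H of the cyclopropene is not acidic because its anion would be antiaromatic, and the new C2 centre is removed in step 10.

Step 10
Reactants: 20 (4R,5S)-3-[2,3-bis(trimethylsilyl)cycloprop-2-ene-1-carbonyl]-4-[(tert-butyldimethylsilyloxy)methyl]-5-(4-methylpent-3-en-1-yl)oxan-2-one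
Product: 22 (4R,5S,Z)-3-{[2,3-bis(trimethylsilyl)cycloprop-2-en-1-yl](trifluoromethylsulfonyloxy)methylidene}-4-[(tert-butyldimethylsilyloxy)methyl]-5-(4-methylpent-3-en-1-yl)oxan-2-one, via sodium enolate 21 (not isolated)
Conditions: NaH, 1,2-dimethoxyethane, 0 °C; then Comins' reagent, 0 → 25 °C; aq. NH4Cl
Reagents that add atoms: N-(5-chloropyridin-2-yl)-1,1,1-trifluoro-N-(trifluoromethylsulfonyl)methanesulfonamide (Comins' reagent), FC(F)(F)S(=O)(=O)N(c1ccc(Cl)cn1)S(=O)(=O)C(F)(F)F
Why: O-sulfonylation of the sodium-chelated enolate of the 1,3-dicarbonyl unit with retention of enolate geometry gives the (Z)-enol triflate, triflate cis to the lactone carbonyl, as step 12 requires.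

Step 11
Reactants: 22 the (Z)-enol triflate lactone
Product: 23 (Z)-1-[2,3-bis(trimethylsilyl)cycloprop-2-en-1-yl]-2-[(2R,3S)-1-(tert-butyldimethylsilyloxy)-3-(hydroxymethyl)-7-methyloct-6-en-2-yl]-3-hydroxyprop-1-en-1-yl trifluoromethanesulfonate
Conditions: i-Bu2AlH (4 equiv), CH2Cl2, −78 → −20 °C; Rochelle salt work-up
Reagents that add atoms: none
Why: 1,2-Hydride reduction of the lactone carbonyl (lactol, then diol) frees the allylic C11 hydroxyl cis to the triflate and the C1' primary hydroxyl, and leaves the enol triflate intact.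

Step 12
Reactants: 23 the (Z)-triflate diol
Product: 24 (2S,3R)-3-{4-[2,3-bis(trimethylsilyl)cycloprop-2-en-1-yl]-5-oxo-2,5-dihydrofuran-3-yl}-4-(tert-butyldimethylsilyloxy)-2-(4-methylpent-3-en-1-yl)butan-1-ol
Conditions: Pd(PPh3)4 (5 mol %), CO (1 atm), n-Bu3N (2 equiv), LiCl, MeCN, 60 °C
Reagents that add atoms: carbon monoxide, [C-]#[O+]
Why: Carbonylative lactonisation of a hydroxy vinyl triflate (oxidative addition of zerovalent palladium, CO insertion, 5-exo capture of the acylpalladium by the cis allylic hydroxyl) closes the butenolide; the C1' hydroxyl would have to form an eight-membered lactone, and the fully substituted bis-silyl cyclopropene is too hindered to bind palladium.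

Step 13
Reactants: 24 the butenolide alcohol
Product: 25 (2S,3R)-3-{4-[2,3-bis(trimethylsilyl)cycloprop-2-en-1-yl]-5-oxo-2,5-dihydrofuran-3-yl}-4-(tert-butyldimethylsilyloxy)-2-(4-methylpent-3-en-1-yl)butyl acetate
Conditions: Ac2O, pyridine, 4-(dimethylamino)pyridine (cat.), CH2Cl2, 0 → 25 °C
Reagents that add atoms: acetic anhydride, CC(=O)OC(C)=O
Why: Nucleophile-catalysed acetylation of the only free hydroxyl.

Step 14
Reactants: 25 the silylated acetate
Product: 26 (2S,3R)-3-[4-(cycloprop-2-en-1-yl)-5-oxo-2,5-dihydrofuran-3-yl]-4-hydroxy-2-(4-methylpent-3-en-1-yl)butyl acetate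
Conditions: Bu4NF (3.3 equiv), AcOH (3.3 equiv), THF, −20 → 0 °C; kept cold and dilute
Reagents that add atoms: none
Why: Fluoride cleaves the primary silyl ether and both vinylic C–Si bonds (the cyclopropenyl carbanion is sp-like, as in an alkynylsilane), while acetic acid buffers the medium so that no alkoxide attacks the acetate or the butenolide or epimerises C1.

Step 15
Reactants: 26 the cyclopropenyl alcohol
Product: 27 (2S,3R)-3-[4-(cycloprop-2-en-1-yl)-5-oxo-2,5-dihydrofuran-3-yl]-2-(4-methylpent-3-en-1-yl)-4-oxobutyl acetate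
Conditions: Dess–Martin periodinane, NaHCO3, CH2Cl2, 0 °C; used at once without chromatography
Reagents that add atoms: none
Why: Dess–Martin oxidation of the primary alcohol under buffered conditions free of Lewis acid, which avoids epimerisation at C1 and an ene cyclisation of the aldehyde onto the side-chain olefin.

Step 16
Reactants: 27 the cyclopropenyl aldehyde; 28 propyne
Product: 29 cyclopropane-fused cyclooctenone butenolide, (1R,4R,6S) with C9=O, C7=C8, 7-methyl and the (2S)-1-acetoxy-6-methylhept-5-en-2-yl group on C1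
Conditions: [Rh(cod)2]BF4 (10 mol %), 1,2-bis(diphenylphosphino)ethane (10 mol %), 28 (10 equiv), ClCH2CH2Cl, 40 °C, sealed tube
Reagents that add atoms: none
Why: Proposed new method: monovalent rhodium inserts into the aldehyde C9–H bond and the acyl rhodium hydride adds syn across the strained C5=C6 bond of the tethered cyclopropene (H to C5, Rh to C6, driven by release of the extra cyclopropene strain) to give a seven-membered acyl(cyclopropyl)rhodacycle; propyne then inserts into the Rh–C6 bond with rhodium on its terminal carbon (C6–C7 formed), and acyl–alkenyl reductive elimination forms C8–C9 and frees the catalyst. The closest known reactions are the rhodium-catalysed formal [6+2] annulation of 4-allenals with alkynes through a seven-membered acyl rhodacycle and the rhodium-catalysed hydroacylation of cyclopropenes. The eight-membered ring is closed as a two-component [6+2] annulation, the last bond by reductive elimination from a nine-membered rhodacycle, with both alkyne carbons ending inside the ring. C4 and C6 arise by desymmetrisation: the tether forces Rh–H onto the cyclopropene face that carries C3, so the ring fusion is cis, and C1 selects one of the two diastereotopic olefinic carbons because allylic 1,3-strain across the tetrasubstituted C2=C3 bond keeps H–C1 and H–C4 in the butenolide plane, which puts the formyl group and only one olefinic carbon on the same face and the future C5 methylene on the face of the side chain, as in the target. The step needs hydrometalation to outrun decarbonylation, propyne insertion to outrun direct acyl–cyclopropyl reductive elimination (which would give a six-membered ketone), and rhodium to end on the unsubstituted alkyne carbon; these are secured by the strained chelating olefin and cationic diphosphine catalyst, by excess propyne, and by the steric bias known from alkyne hydroacylation.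

Step 17
Reactants: 29 the cyclooctenone
Product: 30 (1R,4R,6S,9S)-allylic alcohol (C9–OH, C7=C8 retained)
Conditions: NaBH4, CeCl3·7H2O, MeOH, −78 °C
Reagents that add atoms: none
Why: Luche 1,2-reduction of the enone, with hydride expected to reach C9 from the ring face opposite to the C1 side chain (the face of H–C1), which gives the (9S) alcohol with OH cis to the side chain.

Step 18
Reactants: 30 the allylic alcohol
Product: 31 target, (1R,4R,6R,7S,9S) with the (2S) side chain
Conditions: H2 (50 atm), [Rh(nbd)(dppb)]BF4 (10 mol %), CH2Cl2, 25 °C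
Reagents that add atoms: none
Why: Hydroxyl-directed homogeneous hydrogenation: the cationic rhodium catalyst bound to the C9 hydroxyl delivers H2 to C7=C8 from the hydroxyl face, so H–C7 is cis and the methyl group trans to OH (7S), while the undirected trisubstituted side-chain olefin and the tetrasubstituted butenolide olefin are not reduced.

**Compound list**

1 | pent-4-enal | C=CCCC=O | starting material
2 | 2-methylbut-2-ene | CC=C(C)C | starting material
3 | 5-methylhex-4-enal | CC(C)=CCCC=O | intermediate
4 | nitromethane | C[N+](=O)[O-] | starting material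
5 | 6-methyl-1-nitrohept-5-en-2-ol (racemic, not isolated) | CC(C)=CCCC(O)C[N+](=O)[O-] | intermediate
6 | (E)-6-methyl-1-nitrohepta-1,5-diene | CC(C)=CCC/C=C/[N+](=O)[O-] | intermediate
7 | methyl 4-oxobutanoate | COC(=O)CCC=O | starting material
8 | methyl (3S,4S)-3-formyl-8-methyl-4-(nitromethyl)non-7-enoate | [O-][N+](=O)C[C@@H](CCC=C(C)C)[C@@H](C=O)CC(=O)OC | intermediate
9 | methyl (3S,4S)-3-(hydroxymethyl)-8-methyl-4-(nitromethyl)non-7-enoate (not isolated) | [O-][N+](=O)C[C@@H](CCC=C(C)C)[C@@H](CO)CC(=O)OC | intermediate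
10 | methyl (3S,4S)-3-[(tert-butyldimethylsilyloxy)methyl]-8-methyl-4-(nitromethyl)non-7-enoate | [O-][N+](=O)C[C@@H](CCC=C(C)C)[C@@H](CO[Si](C)(C)C(C)(C)C)CC(=O)OC | intermediate
11 | sodium nitronate of 10 (not isolated) | [Na+].[O-][N+]([O-])=C[C@@H](CCC=C(C)C)[C@@H](CO[Si](C)(C)C(C)(C)C)CC(=O)OC | intermediate
12 | methyl (3S,4S)-3-[(tert-butyldimethylsilyloxy)methyl]-4-formyl-8-methylnon-7-enoate | O=C[C@@H](CCC=C(C)C)[C@@H](CO[Si](C)(C)C(C)(C)C)CC(=O)OC | intermediate
13 | methyl (3S,4S)-3-[(tert-butyldimethylsilyloxy)methyl]-4-(hydroxymethyl)-8-methylnon-7-enoate (not isolated) | OC[C@@H](CCC=C(C)C)[C@@H](CO[Si](C)(C)C(C)(C)C)CC(=O)OC | intermediate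
14 | (4S,5S)-4-[(tert-butyldimethylsilyloxy)methyl]-5-(4-methylpent-3-en-1-yl)oxan-2-one | O1C[C@@H](CCC=C(C)C)[C@@H](CO[Si](C)(C)C(C)(C)C)CC1=O | intermediate
15 | ethyl diazoacetate | CCOC(=O)C=[N+]=[N-] | starting material
16 | bis(trimethylsilyl)acetylene | C[Si](C)(C)C#C[Si](C)(C)C | starting material
17 | ethyl 2,3-bis(trimethylsilyl)cycloprop-2-ene-1-carboxylate | CCOC(=O)C1C([Si](C)(C)C)=C1[Si](C)(C)C | intermediate
18 | N-methoxy-N-methyl-2,3-bis(trimethylsilyl)cycloprop-2-ene-1-carboxamide | CON(C)C(=O)C1C([Si](C)(C)C)=C1[Si](C)(C)C | intermediate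
19 | lithium enolate of 14 (not isolated) | O1C[C@@H](CCC=C(C)C)[C@@H](CO[Si](C)(C)C(C)(C)C)C=C1[O-].[Li+] | intermediate
20 | (4R,5S)-3-[2,3-bis(trimethylsilyl)cycloprop-2-ene-1-carbonyl]-4-[(tert-butyldimethylsilyloxy)methyl]-5-(4-methylpent-3-en-1-yl)oxan-2-one (C3 epimers and enol) | O1C[C@@H](CCC=C(C)C)[C@@H](CO[Si](C)(C)C(C)(C)C)C(C(=O)C2C([Si](C)(C)C)=C2[Si](C)(C)C)C1=O | intermediate
21 | sodium (Z)-enolate of 20 (not isolated) | O1C[C@@H](CCC=C(C)C)[C@@H](CO[Si](C)(C)C(C)(C)C)/C(C1=O)=C(/[O-])C2C([Si](C)(C)C)=C2[Si](C)(C)C.[Na+] | intermediate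
22 | (4R,5S,Z)-3-{[2,3-bis(trimethylsilyl)cycloprop-2-en-1-yl](trifluoromethylsulfonyloxy)methylidene}-4-[(tert-butyldimethylsilyloxy)methyl]-5-(4-methylpent-3-en-1-yl)oxan-2-one | O1C[C@@H](CCC=C(C)C)[C@@H](CO[Si](C)(C)C(C)(C)C)/C(C1=O)=C(/OS(=O)(=O)C(F)(F)F)C2C([Si](C)(C)C)=C2[Si](C)(C)C | intermediate
23 | (Z)-1-[2,3-bis(trimethylsilyl)cycloprop-2-en-1-yl]-2-[(2R,3S)-1-(tert-butyldimethylsilyloxy)-3-(hydroxymethyl)-7-methyloct-6-en-2-yl]-3-hydroxyprop-1-en-1-yl trifluoromethanesulfonate | OC[C@@H](CCC=C(C)C)[C@@H](CO[Si](C)(C)C(C)(C)C)/C(CO)=C(/OS(=O)(=O)C(F)(F)F)C1C([Si](C)(C)C)=C1[Si](C)(C)C | intermediate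
24 | (2S,3R)-3-{4-[2,3-bis(trimethylsilyl)cycloprop-2-en-1-yl]-5-oxo-2,5-dihydrofuran-3-yl}-4-(tert-butyldimethylsilyloxy)-2-(4-methylpent-3-en-1-yl)butan-1-ol | OC[C@@H](CCC=C(C)C)[C@@H](CO[Si](C)(C)C(C)(C)C)C1=C(C2C([Si](C)(C)C)=C2[Si](C)(C)C)C(=O)OC1 | intermediate
25 | (2S,3R)-3-{4-[2,3-bis(trimethylsilyl)cycloprop-2-en-1-yl]-5-oxo-2,5-dihydrofuran-3-yl}-4-(tert-butyldimethylsilyloxy)-2-(4-methylpent-3-en-1-yl)butyl acetate | CC(=O)OC[C@@H](CCC=C(C)C)[C@@H](CO[Si](C)(C)C(C)(C)C)C1=C(C2C([Si](C)(C)C)=C2[Si](C)(C)C)C(=O)OC1 | intermediate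
26 | (2S,3R)-3-[4-(cycloprop-2-en-1-yl)-5-oxo-2,5-dihydrofuran-3-yl]-4-hydroxy-2-(4-methylpent-3-en-1-yl)butyl acetate | CC(=O)OC[C@@H](CCC=C(C)C)[C@@H](CO)C1=C(C2C=C2)C(=O)OC1 | intermediate
27 | (2S,3R)-3-[4-(cycloprop-2-en-1-yl)-5-oxo-2,5-dihydrofuran-3-yl]-2-(4-methylpent-3-en-1-yl)-4-oxobutyl acetate | CC(=O)OC[C@@H](CCC=C(C)C)[C@@H](C=O)C1=C(C2C=C2)C(=O)OC1 | intermediate
28 | propyne | CC#C | starting material
29 | cyclopropane-fused cyclooctenone butenolide, (1R,4R,6S), C9=O, C7=C8, 7-methyl, (2S)-1-acetoxy-6-methylhept-5-en-2-yl on C1 | CC(=O)OC[C@@H](CCC=C(C)C)[C@@H]1C2=C(C(=O)OC2)[C@@H]2C[C@@H]2C(C)=CC1=O | intermediate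
30 | (1R,4R,6S,9S)-allylic alcohol corresponding to 29 | CC(=O)OC[C@@H](CCC=C(C)C)[C@@H]1C2=C(C(=O)OC2)[C@@H]2C[C@@H]2C(C)=C[C@@H]1O | intermediate
31 | target CNP0267808.2, (1R,4R,6R,7S,9S) with (2S) side chain | CC(=O)OC[C@@H](CCC=C(C)C)[C@@H]1C2=C(C(=O)OC2)[C@@H]2C[C@@H]2[C@@H](C)C[C@@H]1O | target

**Step count and risks**

Total steps: 18. Longest linear sequence: 16 (steps 1–6 and 9–18, from pent-4-enal); the cyclopropene branch (steps 7–8) joins at step 9.

Steps most likely to fail:

1. Step 16 (key step). The acyl rhodium hydride may decarbonylate, the rhodacycle may collapse by direct acyl–cyclopropyl reductive elimination to a six-membered ketone before propyne is taken up, or propyne may insert with the opposite orientation or oligomerise. The fallback makes the two bonds one at a time with known reaction types and sets out from aldehyde 27. Indium-mediated Barbier addition of 2,3-dibromopropene (In, THF/H2O, 25 °C) forms C8–C9 and gives the 2-bromoallyl carbinol F1, the (9S) epimer being separated if both form. An intramolecular reductive Heck reaction (Pd(OAc)2, PPh3, HCO2Na, Bu4NCl, DMF, 60 °C) then forms C6–C7 and gives the exo-methylene alcohol F2. In it zerovalent palladium inserts into the C7–Br bond, the alkenylpalladium adds syn across the cyclopropene on the tether face (same cis fusion and same choice of olefinic carbon as argued for step 16), and formate reduces the cyclopropylpalladium, which has no syn β-hydrogen. Hydroxyl-directed hydrogenation of the 1,1-disubstituted olefin of F2 under the conditions of step 18 places H on C7 from the hydroxyl face and comes back to the route at target 31.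

2. Step 14. Under fluoride the acetate may be lost or may migrate, the butenolide may be opened by the liberated C9 alkoxide, and the unsubstituted cyclopropene may condense with itself (ene reaction) during isolation. The fallback changes the order of unmasking so that the free cyclopropene is made last and never isolated, and sets out from 25. HF·pyridine/pyridine (THF, 0 °C) removes only the primary silyl ether to give alcohol F3, which still carries the silyl-capped cyclopropene. Dess–Martin oxidation (NaHCO3, CH2Cl2, 0 °C) gives aldehyde F4. The two vinylic silyl groups are then cleaved with Bu4NF/AcOH (THF, −78 °C), and the cold, filtered solution is used directly, which comes back to the route at 27.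

3. Step 17. Hydride delivery to the medium-ring enone may show poor facial selectivity and give mainly the C9 epimer. The fallback corrects the centre by inversion and sets out from 29. The epimeric (9R) alcohol F5 obtained from the same reduction is subjected to a Mitsunobu reaction with chloroacetic acid (PPh3, diisopropyl azodicarboxylate, toluene, 0 °C) to give the inverted (9S) chloroacetate F6. Thiourea/NaHCO3 (EtOH, 50 °C) removes the chloroacetyl group without touching the acetate and comes back to the route at 30.

Further compounds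
F1 | step 16 | (2S,3R,4S)-6-bromo-3-[4-(cycloprop-2-en-1-yl)-5-oxo-2,5-dihydrofuran-3-yl]-4-hydroxy-2-(4-methylpent-3-en-1-yl)hept-6-en-1-yl acetate | CC(=O)OC[C@@H](CCC=C(C)C)[C@@H]([C@@H](O)CC(Br)=C)C1=C(C2C=C2)C(=O)OC1
F2 | step 16 | (1R,4R,6S,9S)-7-methylidene analogue of 31 (C7=CH2 in place of C7–CH3, C9–OH) | CC(=O)OC[C@@H](CCC=C(C)C)[C@@H]1C2=C(C(=O)OC2)[C@@H]2C[C@@H]2C(=C)C[C@@H]1O
F3 | step 14 | (2S,3R)-3-{4-[2,3-bis(trimethylsilyl)cycloprop-2-en-1-yl]-5-oxo-2,5-dihydrofuran-3-yl}-4-hydroxy-2-(4-methylpent-3-en-1-yl)butyl acetate | CC(=O)OC[C@@H](CCC=C(C)C)[C@@H](CO)C1=C(C2C([Si](C)(C)C)=C2[Si](C)(C)C)C(=O)OC1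
F4 | step 14 | (2S,3R)-3-{4-[2,3-bis(trimethylsilyl)cycloprop-2-en-1-yl]-5-oxo-2,5-dihydrofuran-3-yl}-2-(4-methylpent-3-en-1-yl)-4-oxobutyl acetate | CC(=O)OC[C@@H](CCC=C(C)C)[C@@H](C=O)C1=C(C2C([Si](C)(C)C)=C2[Si](C)(C)C)C(=O)OC1
F5 | step 17 | (1R,4R,6S,9R)-allylic alcohol, the C9 epimer of 30 | CC(=O)OC[C@@H](CCC=C(C)C)[C@@H]1C2=C(C(=O)OC2)[C@@H]2C[C@@H]2C(C)=C[C@H]1O
F6 | step 17 | (9S)-chloroacetate of 30 | CC(=O)OC[C@@H](CCC=C(C)C)[C@@H]1C2=C(C(=O)OC2)[C@@H]2C[C@@H]2C(C)=C[C@@H]1OC(=O)CCl
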